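**Plan**

- Ring letters: A is the terminal 2,4,6-trihydroxyphenoxy ring; B the central ring (OH at C-1, O–ring A at C-3, O–ring C at C-5); C the pentasubstituted ring (ether O at C-1, OH at C-2, C-4 and C-6, ring D at C-5); D the C-bound 2,4,6-trihydroxyphenyl ring.
- Enabling feature: C-5 of ring C and C-1 of ring D each lie between two hydroxyl-bearing carbons (C-4/C-6 and C-2/C-6). Each is therefore a latent malonate carbon, and the C-5(C)–C-1(D) bond is the middle bond of an ethane-1,1,2,2-tetracarboxylate. Without the ether, rings C and D are a symmetric hexahydroxybiphenyl with four equivalent C–H sites.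
- Cuts, in order: the ten O–H bonds (kept as O–CH3); the O–C-5 and O–C-3 aryl ether bonds of ring B; the C-1–O bond of ring C back to C–H (through a formyl group); last, C-3–C-4 and C-1–C-6 of ring C together with C-2–C-3 and C-5–C-6 of ring D.
- Forward: rings C and D are built together in step 1 around the central bond that is already present. Decarboxylation, methylation and formylation/Dakin oxidation then give the ring C–D phenol. Ring A is joined to ring B, ring B to ring C, and the methyl groups are removed last.
- Stereochemistry: nothing has to be set. The target has no stereocentre, and the tetra-ortho-substituted biaryl axis is not stereogenic because ring D is symmetric about it.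

Key step: step 1

Remark on the chemistry: the four starting materials are taken as commercial, and all free polyphenols are handled under argon because they oxidise easily.

**Route**

Step 1
Reactants: 1 tetraethyl ethane-1,1,2,2-tetracarboxylate; 2 diethyl 3-oxopentanedioate (3 equiv)
Product: 4 tetraethyl 2,2',4,4',6,6'-hexahydroxybiphenyl-3,3',5,5'-tetracarboxylate, via half-annulated arylmalonate 3 (not isolated)
Conditions: NaOEt (6 equiv), EtOH, reflux; EtOH distilled off, 140 °C, N2; then aq HCl, 0 °C
Reagents that add atoms: none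
Why: Proposed new method: ethoxide converts 2 into its enolate, one α-carbon of which C-acylates an ester of one malonate half of 1 (crossed Claisen), and the second α-carbon then attacks the geminal ester in a 6-exo-trig Dieckmann closure; loss of two ethoxides and enolisation of the cyclohexane-1,3,5-trione give the phloroglucinolate 3, on whose remaining arylmalonate half a second molecule of 2 repeats the sequence and closes the other ring in the same 6-exo-trig Dieckmann mode. The closest known reaction is the sodium alkoxide condensation of diethyl malonate with diethyl 3-oxopentanedioate to diethyl 2,4,6-trihydroxybenzene-1,3-dicarboxylate, which has not been carried out twice on an ethane-1,1,2,2-tetracarboxylate. No stereocentre is created, and the biaryl axis of 4 is not stereogenic because each ring is symmetric about it. The step needs complete C-acylation on both halves in competition with self-condensation of 2; the doubly activated nucleophile in excess, removal of ethanol from the melt and the irreversible aromatisation of each ring to a stabilised polyanion should provide it, and any benzofuranone formed from 3 by attack of an ortho-phenoxide on its malonate is itself an activated aryl ester that can re-enter the sequence. Since both rings are assembled around carbons that are sp3 in 1, the tetra-ortho-oxygenated aryl–aryl bond never has to be made by coupling, and the twofold symmetry of 4 leaves no regiochemical question.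

Step 2
Reactants: 4 tetraethyl 2,2',4,4',6,6'-hexahydroxybiphenyl-3,3',5,5'-tetracarboxylate
Product: 6 biphenyl-2,2',4,4',6,6'-hexol, via tetracarboxylic acid 5 (not isolated)
Conditions: aq NaOH (degassed), reflux, N2; then HCl to pH 1, 80 °C
Reagents that add atoms: none
Why: Ester saponification followed by decarboxylation of the phloroglucinolcarboxylic acids, which lose CO2 readily through their keto tautomers (vinylogous β-keto acids), as in the classical preparation of phloroglucinol from its tricarboxylic ester; oxygen is excluded because the hexol is oxidation-prone.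

Step 3
Reactants: 6 biphenyl-2,2',4,4',6,6'-hexol
Product: 7 2,2',4,4',6,6'-hexamethoxybiphenyl
Conditions: Me2SO4 (excess), K2CO3, acetone, reflux, N2
Reagents that add atoms: dimethyl sulfate, COS(=O)(=O)OC
Why: Williamson O-methylation; the hard electrophile dimethyl sulfate with a weak base in acetone favours O- over C-alkylation of the phloroglucinol rings and should cap all six phenols.

Step 4
Reactants: 7 2,2',4,4',6,6'-hexamethoxybiphenyl
Product: 9 2,2',4,4',6,6'-hexamethoxybiphenyl-3-carbaldehyde, via iminium chloride 8 (not isolated)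
Conditions: POCl3 (1.0 equiv), DMF, 0 °C to rt; then aq NaOH, 0 °C
Reagents that add atoms: N,N-dimethylformamide, CN(C)C=O; water, O
Why: Vilsmeier–Haack formylation at one of the four equivalent C–H positions, each activated by two ortho and one para methoxy group; the formyl group deactivates only its own ring, so one equivalent of reagent and recycling of unreacted 7 are used to limit attack on the other ring.

Step 5
Reactants: 9 2,2',4,4',6,6'-hexamethoxybiphenyl-3-carbaldehyde
Product: 11 2,2',4,4',6,6'-hexamethoxybiphenyl-3-ol, via aryl formate 10 (not isolated)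
Conditions: 30% aq H2O2 (1.2 equiv), H2SO4 (cat.), MeOH–CH2Cl2, rt
Reagents that add atoms: hydrogen peroxide, OO
Why: Acid-catalysed Dakin oxidation (Baeyer–Villiger-type aryl migration in the peroxyhemiacetal), in which the very electron-rich aryl group migrates in preference to hydrogen and the formate 10 is methanolysed in the same pot; only a small excess of peroxide is used because the product phenol is easily oxidised.

Step 6
Reactants: 12 2,4,6-trimethoxybenzaldehyde
Product: 14 2,4,6-trimethoxyphenol, via aryl formate 13 (not isolated)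
Conditions: 30% aq H2O2 (1.2 equiv), H2SO4 (cat.), MeOH, rt
Reagents that add atoms: hydrogen peroxide, OO
Why: The same acid-catalysed Dakin oxidation, on the aldehyde class for which it is best established (ortho/para-methoxybenzaldehydes).

Step 7
Reactants: 14 2,4,6-trimethoxyphenol; 15 1-bromo-3-iodo-5-methoxybenzene (1.3 equiv)
Product: 16 1-bromo-3-methoxy-5-(2,4,6-trimethoxyphenoxy)benzene
Conditions: CuI (10 mol%), picolinic acid (20 mol%), K3PO4, DMSO, 80 °C, Ar
Reagents that add atoms: none
Why: Ullmann-type copper-catalysed aryl ether synthesis with a picolinate ligand, which accepts doubly ortho-substituted phenols; the C–I bond reacts below the temperature needed for C–Br, so the bromide should be kept for step 8.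

Step 8
Reactants: 11 2,2',4,4',6,6'-hexamethoxybiphenyl-3-ol; 16 1-bromo-3-methoxy-5-(2,4,6-trimethoxyphenoxy)benzene
Product: 17 2,2',4,4',6,6'-hexamethoxy-3-[3-methoxy-5-(2,4,6-trimethoxyphenoxy)phenoxy]biphenyl
Conditions: CuI (20 mol%), picolinic acid (40 mol%), K3PO4, DMSO, 105 °C, Ar
Reagents that add atoms: none
Why: The same Ullmann-type C–O coupling, now at an unhindered 3,5-dioxygenated aryl bromide, so that the only hindered partner is the phenoxide of 11, the role in which ortho-flanked phenols are known to couple.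

Step 9
Reactants: 17 2,2',4,4',6,6'-hexamethoxy-3-[3-methoxy-5-(2,4,6-trimethoxyphenoxy)phenoxy]biphenyl
Product: 18 3-[3-hydroxy-5-(2,4,6-trihydroxyphenoxy)phenoxy]biphenyl-2,2',4,4',6,6'-hexol (CNP0260439.0)
Conditions: BBr3 (30 equiv), CH2Cl2, −78 °C to rt; then H2O, 0 °C
Reagents that add atoms: none
Why: Lewis-acid ether cleavage: BBr3 coordinates each methoxy oxygen and bromide removes the methyl group by SN2, while the diaryl ether and biaryl bonds are inert because no such displacement is possible at an aryl carbon.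

**Compound list**

1 | tetraethyl ethane-1,1,2,2-tetracarboxylate | CCOC(=O)C(C(=O)OCC)C(C(=O)OCC)C(=O)OCC | starting material
2 | diethyl 3-oxopentanedioate | CCOC(=O)CC(=O)CC(=O)OCC | starting material
3 | diethyl 5-(1,3-diethoxy-1,3-dioxopropan-2-yl)-2,4,6-trihydroxybenzene-1,3-dicarboxylate (half-annulated arylmalonate, present as its sodium salt) | CCOC(=O)C(C(=O)OCC)c1c(O)c(C(=O)OCC)c(O)c(C(=O)OCC)c1O | intermediate (not isolated)
4 | tetraethyl 2,2',4,4',6,6'-hexahydroxybiphenyl-3,3',5,5'-tetracarboxylate | CCOC(=O)c1c(O)c(C(=O)OCC)c(O)c(-c2c(O)c(C(=O)OCC)c(O)c(C(=O)OCC)c2O)c1O | intermediate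
5 | 2,2',4,4',6,6'-hexahydroxybiphenyl-3,3',5,5'-tetracarboxylic acid | OC(=O)c1c(O)c(C(=O)O)c(O)c(-c2c(O)c(C(=O)O)c(O)c(C(=O)O)c2O)c1O | intermediate (not isolated)
6 | biphenyl-2,2',4,4',6,6'-hexol | Oc1cc(O)c(-c2c(O)cc(O)cc2O)c(O)c1 | intermediate
7 | 2,2',4,4',6,6'-hexamethoxybiphenyl | COc1cc(OC)c(-c2c(OC)cc(OC)cc2OC)c(OC)c1 | intermediate
8 | N-[(2,2',4,4',6,6'-hexamethoxybiphenyl-3-yl)methylidene]-N-methylmethanaminium chloride | C[N+](C)=Cc1c(OC)cc(OC)c(-c2c(OC)cc(OC)cc2OC)c1OC.[Cl-] | intermediate (not isolated)
9 | 2,2',4,4',6,6'-hexamethoxybiphenyl-3-carbaldehyde | O=Cc1c(OC)cc(OC)c(-c2c(OC)cc(OC)cc2OC)c1OC | intermediate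
10 | 2,2',4,4',6,6'-hexamethoxybiphenyl-3-yl formate | O=COc1c(OC)cc(OC)c(-c2c(OC)cc(OC)cc2OC)c1OC | intermediate (not isolated)
11 | 2,2',4,4',6,6'-hexamethoxybiphenyl-3-ol | Oc1c(OC)cc(OC)c(-c2c(OC)cc(OC)cc2OC)c1OC | intermediate
12 | 2,4,6-trimethoxybenzaldehyde | COc1cc(OC)c(C=O)c(OC)c1 | starting material
13 | 2,4,6-trimethoxyphenyl formate | COc1cc(OC)c(OC=O)c(OC)c1 | intermediate (not isolated)
14 | 2,4,6-trimethoxyphenol | COc1cc(OC)c(O)c(OC)c1 | intermediate
15 | 1-bromo-3-iodo-5-methoxybenzene | COc1cc(Br)cc(I)c1 | starting material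
16 | 1-bromo-3-methoxy-5-(2,4,6-trimethoxyphenoxy)benzene | COc1cc(Br)cc(Oc2c(OC)cc(OC)cc2OC)c1 | intermediate
17 | 2,2',4,4',6,6'-hexamethoxy-3-[3-methoxy-5-(2,4,6-trimethoxyphenoxy)phenoxy]biphenyl | COc1cc(Oc2c(OC)cc(OC)cc2OC)cc(Oc2c(OC)cc(OC)c(-c3c(OC)cc(OC)cc3OC)c2OC)c1 | intermediate
18 | 3-[3-hydroxy-5-(2,4,6-trihydroxyphenoxy)phenoxy]biphenyl-2,2',4,4',6,6'-hexol (CNP0260439.0) | Oc1cc(Oc2c(O)cc(O)cc2O)cc(Oc2c(O)cc(O)c(-c3c(O)cc(O)cc3O)c2O)c1 | target

**Step count and risks**

Total step count: 9. Longest linear sequence: 7 steps (steps 1, 2, 3, 4, 5, 8, 9); the ring A–B branch is steps 6 and 7.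

Steps most likely to fail:

Step 1 (proposed new method). The second Claisen–Dieckmann sequence may stall on the hindered, easily deprotonated arylmalonate half of 3, while base-mediated self-condensation of 2 uses up the nucleophile. The fallback uses known chemistry and makes the biaryl bond by aryl–aryl coupling instead. Setting out from 2, the long-known alkoxide condensation with diethyl malonate (NaOEt, 140 °C) would give diethyl 2,4,6-trihydroxybenzene-1,3-dicarboxylate F1. Hydrolysis and decarboxylation as in step 2 would give benzene-1,3,5-triol F2, and methylation as in step 3 would give 1,3,5-trimethoxybenzene F3. Iodination (N-iodosuccinimide, MeCN, rt) would give 2-iodo-1,3,5-trimethoxybenzene F4, and Ullmann homocoupling (Cu powder, 230 °C) would come back to the route at 7.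

Step 8. Carbon–oxygen bond formation at copper may be slow for the doubly flanked, buttressed phenoxide of 11, so that oxidation of this electron-rich phenol and reductive loss of bromine from 16 take over. The fallback replaces both copper couplings by nucleophilic aromatic substitution on a nitro-activated ring B. Setting out from 14, reaction with commercial 1,3-difluoro-5-methoxy-2-nitrobenzene (2 equiv, K2CO3, DMF, rt) would give 1-fluoro-5-methoxy-2-nitro-3-(2,4,6-trimethoxyphenoxy)benzene F5. Displacement of the second ortho-fluorine by 11 (K2CO3, DMF, 60 °C) would give 2,2',4,4',6,6'-hexamethoxy-3-[5-methoxy-2-nitro-3-(2,4,6-trimethoxyphenoxy)phenoxy]biphenyl F6. Reduction (H2, Pd/C, EtOAc) would give 2-[(2,2',4,4',6,6'-hexamethoxybiphenyl-3-yl)oxy]-4-methoxy-6-(2,4,6-trimethoxyphenoxy)aniline F7. Reductive deamination through the diazonium ion (tert-butyl nitrite, DMF, 65 °C) would remove the nitrogen from the carbon between the two ether carbons, restore the 1,3,5-pattern of ring B and come back to the route at 17.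

Step 9. Cleavage of the ten ethers may stay incomplete (the flanked ones on ring C last), and the polyphenol may degrade by oxidation or acid during the long exposure and the work-up. The fallback changes the protecting group to benzyl so that the last step is a neutral hydrogenolysis.

- Ring C–D part: setting out from 6, benzylation (BnBr, K2CO3, DMF, rt) would give 2,2',4,4',6,6'-hexakis(benzyloxy)biphenyl F8. Formylation as in step 4 would give 2,2',4,4',6,6'-hexakis(benzyloxy)biphenyl-3-carbaldehyde F9, and Dakin oxidation as in step 5 would give 2,2',4,4',6,6'-hexakis(benzyloxy)biphenyl-3-ol F10.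
- Ring A–B part: commercial 1,3,5-tris(benzyloxy)benzene would be formylated to 2,4,6-tris(benzyloxy)benzaldehyde F11 and oxidised to 2,4,6-tris(benzyloxy)phenol F12. Commercial 3-bromo-5-iodophenol would be benzylated to 1-(benzyloxy)-3-bromo-5-iodobenzene F13. Coupling of F12 and F13 as in step 7 would give 1-(benzyloxy)-3-bromo-5-[2,4,6-tris(benzyloxy)phenoxy]benzene F14.
- Union and release: coupling of F10 and F14 as in step 8 would give 2,2',4,4',6,6'-hexakis(benzyloxy)-3-{3-(benzyloxy)-5-[2,4,6-tris(benzyloxy)phenoxy]phenoxy}biphenyl F15, and hydrogenolysis (H2, Pd/C, EtOAc–MeOH, rt) would come back to the route at 18.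

**Further compounds**

F1 | step 1 | diethyl 2,4,6-trihydroxybenzene-1,3-dicarboxylate | CCOC(=O)c1c(O)cc(O)c(C(=O)OCC)c1O
F2 | step 1 | benzene-1,3,5-triol | Oc1cc(O)cc(O)c1
F3 | step 1 | 1,3,5-trimethoxybenzene | COc1cc(OC)cc(OC)c1
F4 | step 1 | 2-iodo-1,3,5-trimethoxybenzene | COc1cc(OC)c(I)c(OC)c1
F5 | step 8 | 1-fluoro-5-methoxy-2-nitro-3-(2,4,6-trimethoxyphenoxy)benzene | COc1cc(F)c([N+](=O)[O-])c(Oc2c(OC)cc(OC)cc2OC)c1
F6 | step 8 | 2,2',4,4',6,6'-hexamethoxy-3-[5-methoxy-2-nitro-3-(2,4,6-trimethoxyphenoxy)phenoxy]biphenyl | COc1cc(Oc2c(OC)cc(OC)cc2OC)c([N+](=O)[O-])c(Oc2c(OC)cc(OC)c(-c3c(OC)cc(OC)cc3OC)c2OC)c1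
F7 | step 8 | 2-[(2,2',4,4',6,6'-hexamethoxybiphenyl-3-yl)oxy]-4-methoxy-6-(2,4,6-trimethoxyphenoxy)aniline | COc1cc(Oc2c(OC)cc(OC)cc2OC)c(N)c(Oc2c(OC)cc(OC)c(-c3c(OC)cc(OC)cc3OC)c2OC)c1
F8 | step 9 | 2,2',4,4',6,6'-hexakis(benzyloxy)biphenyl | c1ccccc1COc1cc(OCc2ccccc2)c(-c2c(OCc3ccccc3)cc(OCc3ccccc3)cc2OCc2ccccc2)c(OCc2ccccc2)c1
F9 | step 9 | 2,2',4,4',6,6'-hexakis(benzyloxy)biphenyl-3-carbaldehyde | O=Cc1c(OCc2ccccc2)cc(OCc2ccccc2)c(-c2c(OCc3ccccc3)cc(OCc3ccccc3)cc2OCc2ccccc2)c1OCc1ccccc1
F10 | step 9 | 2,2',4,4',6,6'-hexakis(benzyloxy)biphenyl-3-ol | Oc1c(OCc2ccccc2)cc(OCc2ccccc2)c(-c2c(OCc3ccccc3)cc(OCc3ccccc3)cc2OCc2ccccc2)c1OCc1ccccc1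
F11 | step 9 | 2,4,6-tris(benzyloxy)benzaldehyde | O=Cc1c(OCc2ccccc2)cc(OCc2ccccc2)cc1OCc1ccccc1
F12 | step 9 | 2,4,6-tris(benzyloxy)phenol | Oc1c(OCc2ccccc2)cc(OCc2ccccc2)cc1OCc1ccccc1
F13 | step 9 | 1-(benzyloxy)-3-bromo-5-iodobenzene | Brc1cc(I)cc(OCc2ccccc2)c1
F14 | step 9 | 1-(benzyloxy)-3-bromo-5-[2,4,6-tris(benzyloxy)phenoxy]benzene | Brc1cc(OCc2ccccc2)cc(Oc2c(OCc3ccccc3)cc(OCc3ccccc3)cc2OCc2ccccc2)c1
F15 | step 9 | 2,2',4,4',6,6'-hexakis(benzyloxy)-3-{3-(benzyloxy)-5-[2,4,6-tris(benzyloxy)phenoxy]phenoxy}biphenyl | c1ccccc1COc1cc(Oc2c(OCc3ccccc3)cc(OCc3ccccc3)cc2OCc2ccccc2)cc(Oc2c(OCc3ccccc3)cc(OCc3ccccc3)c(-c3c(OCc4ccccc4)cc(OCc4ccccc4)cc3OCc3ccccc3)c2OCc2ccccc2)c1
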